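The runs are simulated on assumed constants.

At early times the maple run already shows the difficulty: by 0.833 min starting material reads 15 % of the charge while target reads 0 %, so what has left the starting material does not stand as target. We have to rank the set-ups below.

| setting | maple | birch | elm | ash | south-west | south | north-west | west |
|---|---|---|---|---|---|---|---|---|
| starting material | 0.10 M | 0.067 M | 0.15 M | 0.10 M | 0.10 M | 0.10 M | 0.10 M | 0.10 M |
| coupling partner | 0.18 M | 0.18 M | 0.18 M | 0.27 M | 0.180 M | 0.180 M | 0.180 M | 0.180 M |
| remark | run made earlier | run made earlier | run made earlier | run made earlier | a tube with plug flow, the mixed feed as stated, residence time 6.0 min | a single well-mixed tank run continuously and read at steady state, 30.0 min in it on average | one stirred flow tank at steady state, fed with the mixture as stated, mean residence time 6.0 min | everything together in a closed stirred flask, run for 6.0 min |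
| time |  |  |  |  | 6.0 min |  |  | 6.0 min |

| run | time / min | target / % | starting material / % |
|---|---|---|---|
| maple | 0.833 | 0 | 15 |
| maple | 2.00 | 11 | 2 |
| maple | 2.50 | 19 | 1 |
| maple | 4.00 | 33 | 0 |
| birch | 0.833 | 1 | 21 |
| birch | 2.50 | 19 | 0 |
| birch | 5.00 | 42 | 0 |
| birch | 8.00 | 60 | 0 |
| elm | 0.833 | 5 | 16 |
| elm | 2.50 | 22 | 2 |
| elm | 5.00 | 36 | 0 |
| elm | 8.00 | 50 | 0 |
| ash | 2.00 | 19 | 1 |
| ash | 4.00 | 46 | 0 |
| ash | 5.00 | 51 | 1 |
| ash | 8.00 | 71 | 0 |

(each reading ± 1.5 percentage points)

- the stated concentrations are those of everything mixed, before any reaction; amounts are the same in each set-up
- the earlier runs were made in a closed, stirred flask
- a reading or a percentage of target counts all its forms, free or not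

1. the set-up with the highest amount of target at the outlet or at the end, in percent of the starting material put in ("none" if the first two lie within 2 percentage points) (south-west / south / north-west / west / none)
2. amount of target at the outlet or at the end, in percent of the starting material put in, south-west
3. amount of target at the outlet or at the end, in percent of the starting material put in, south
4. amount of target at the outlet or at the end, in percent of the starting material put in, north-west
5. amount of target at the outlet or at the end, in percent of the starting material put in, west

In the maple run starting material falls at 2.28 min⁻¹. From 2.00 min to 4.00 min, the part of the charge not read as target shrinks at 0.142 min⁻¹. We call this second reading the slow-step constant, the fraction of that remaining part turned into target per minute at the maple charge. Starting material goes much faster than that, so we reckon the vessels by the slow step.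

Take the settings in turn. Changing from the closed flask west to the tube south-west is the zero of our scale: each plug in the tube lives the flask's history, so by hand the difference is nil. Continuing maple from its last reading at the slow-step constant gives 49.6 % for both at 6.0 min.

Next comes mixing. For a first-order step, a tank passes the count (constant times mean time) divided by one plus the count. North-west has a count of 0.852, so its share is 46.0 %, less than our figure for west. Then comes mean time: south has a count of 4.26 and a share of 81.0 %, more than our figure for west. These shares omit the lag and the partner used, so we commit to the order rather than to the figures: south, then west with south-west, then north-west.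

The forecast gives 46 % for west and 46 % for south-west, 35 % for north-west, and 70 % for south, within 63 % to 77 %: “The long-residence tank wins.” Its figures for west, north-west and south lie lower than ours , but its order is ours.

The simulation gives 47.3 % for west, 47.3 % for south-west, 33.1 % for north-west and 61.4 % for south, so south stands highest.

    starting material → intermediate A (k = 2.20 min⁻¹)
    intermediate A → intermediate B (k = 0.800 min⁻¹)
    coupling partner + intermediate B → target (k = 1.20 M⁻¹ min⁻¹)
    coupling partner + intermediate B ⇌ intermediate C (K = 3.80 M⁻¹, k = 0.0580 M⁻¹ min⁻¹)
    starting material + target → side product (k = 3.40 M⁻¹ min⁻¹)
    coupling partner + target ⇌ idle adduct, settled at all times (K = 15.0 M⁻¹)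

North-west reaches 0.720 of its tank share and south 0.758 of its own, and south lies under the forecast's range. In south-west, the half-life of intermediate B by coupling with partner alone, at the concentrations as charged, is 3.2 min, longer than the 0.32 min of starting material and the 0.87 min of intermediate A, so on these half-lives that coupling is the rate-limiting step. At the south-west outlet, intermediate B stands at 49.1 % of the starting material charged.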